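The C-3a acetate at the ring fusion (furo[3,4-c]furan numbering: C-1 veratryl, C-4 guaiacyl, C-6a the ring-fusion CH) is read as the Baeyer–Villiger product of an angular acetyl group, and a 3-acetyl-5-aryltetrahydrofuran is what a pinacol-terminated Prins cyclisation leaves. The key step exploits this: in a veratraldehyde acetal of a 2-(2-aryl-2,5-dihydrofuran-3-yl)propane-1,2-diol, the ring alkene attacks the oxocarbenium ion to form the C-1–C-6a bond, and the O–CH2 carbon then shifts to C-3a, which contracts the oxane to ring B (O-2, C-1, C-6a, C-3a, C-3) and sets three stereocentres from the one at C-4. The precursor is a dioxolane-substituted dihydrofuran, not a furofuran.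

Key step: step 7

Assumption: in step 2 the (S,S)-ligand is taken to give the (R)-carbinol (the antipodal ligand is used if the sense is opposite); compounds 9 and 11 are carried as mixtures at the centres that step 7 destroys.

Step 1
Reactants: 1 vanillin (4-hydroxy-3-methoxybenzaldehyde)
Product: 2 3-methoxy-4-[tri(propan-2-yl)silyloxy]benzaldehyde
Conditions: TIPSCl, imidazole, DMF, rt
Reagents that add atoms: chlorotri(propan-2-yl)silane (TIPSCl), CC(C)[Si](Cl)(C(C)C)C(C)C
Why: Imidazole-mediated silylation of the phenol gives an aryl silyl ether that should survive the organozinc, hydride, osmium, tin tetrachloride and peracid steps and falls to fluoride at the end.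

Step 2
Reactants: 2 3-methoxy-4-[tri(propan-2-yl)silyloxy]benzaldehyde; 3 propyne
Product: 5 (1R)-1-{3-methoxy-4-[tri(propan-2-yl)silyloxy]phenyl}but-2-yn-1-ol, via methyl(prop-1-yn-1-yl)zinc 4 (not isolated)
Conditions: Me2Zn, (S,S)-ProPhenol (10 mol %), Ph3PO (20 mol %), PhMe, 4 °C; aq NH4Cl
Reagents that add atoms: none
Why: Catalytic asymmetric alkynylation, in which the dinuclear zinc–ProPhenol complex delivers the zinc alkynylide 4 to one face of the aryl aldehyde, so that the catalyst sets the benzylic carbinol centre (the future C-4) as R.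

Step 3
Reactants: 5 (1R)-1-{3-methoxy-4-[tri(propan-2-yl)silyloxy]phenyl}but-2-yn-1-ol; 6 allyl bromide (3-bromoprop-1-ene)
Product: 7 {2-methoxy-4-[(1R)-1-(prop-2-en-1-yloxy)but-2-yn-1-yl]phenoxy}tri(propan-2-yl)silane
Conditions: NaH, Bu4NI (cat.), THF, 0 °C to rt
Reagents that add atoms: none
Why: Williamson ether synthesis, in which NaH deprotonates the propargylic alcohol and SN2 attack on allyl bromide gives the 1,6-enyne without touching the stereocentre.

Step 4
Reactants: 7 {2-methoxy-4-[(1R)-1-(prop-2-en-1-yloxy)but-2-yn-1-yl]phenoxy}tri(propan-2-yl)silane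
Product: 8 {2-methoxy-4-[(2R)-3-(prop-1-en-2-yl)-2,5-dihydrofuran-2-yl]phenoxy}tri(propan-2-yl)silane
Conditions: second-generation Grubbs catalyst RuCl2(=CHPh)(PCy3)(H2IMes) (5 mol %), CH2Cl2, 40 °C
Reagents that add atoms: none
Why: Ring-closing enyne metathesis in the exo mode should form the 2,5-dihydrofuran and transfer the terminal methylene to the distal alkyne carbon, which gives the 3-isopropenyl diene and leaves the C-2 centre unchanged.

Step 5
Reactants: 8 {2-methoxy-4-[(2R)-3-(prop-1-en-2-yl)-2,5-dihydrofuran-2-yl]phenoxy}tri(propan-2-yl)silane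
Product: 9 2-[(2R)-2-{3-methoxy-4-[tri(propan-2-yl)silyloxy]phenyl}-2,5-dihydrofuran-3-yl]propane-1,2-diol (both epimers at the carbinol carbon)
Conditions: K2OsO4·2H2O (2 mol %), NMO, acetone/H2O (4:1), 0 °C
Reagents that add atoms: 4-methylmorpholine 4-oxide (NMO), C[N+]1([O-])CCOCC1; water, O
Why: Catalytic osmium tetroxide syn-dihydroxylation with NMO as reoxidant should take the unhindered 1,1-disubstituted alkene, because the ring alkene is shielded by the aryl group and deactivated by two allylic C–O bonds; the new carbinol centre needs no control since it becomes the acetyl carbonyl carbon in step 7.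

Step 6
Reactants: 9 2-[(2R)-2-{3-methoxy-4-[tri(propan-2-yl)silyloxy]phenyl}-2,5-dihydrofuran-3-yl]propane-1,2-diol; 10 veratraldehyde (3,4-dimethoxybenzaldehyde)
Product: 11 {4-[(2R)-3-[2-(3,4-dimethoxyphenyl)-4-methyl-1,3-dioxolan-4-yl]-2,5-dihydrofuran-2-yl]-2-methoxyphenoxy}tri(propan-2-yl)silane (mixture at dioxolane C-2 and C-4)
Conditions: PPTS (10 mol %), PhH, reflux, Dean–Stark trap
Reagents that add atoms: none
Why: Acid-catalysed acetalisation with azeotropic removal of water converts the 1,2-diol and the aldehyde into the 1,3-dioxolane, whose new acetal centre is destroyed on ionisation in step 7.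

Step 7
Reactants: 11 {4-[(2R)-3-[2-(3,4-dimethoxyphenyl)-4-methyl-1,3-dioxolan-4-yl]-2,5-dihydrofuran-2-yl]-2-methoxyphenoxy}tri(propan-2-yl)silane
Product: 14 1-[(1S,3aS,4R,6aR)-1-(3,4-dimethoxyphenyl)-4-{3-methoxy-4-[tri(propan-2-yl)silyloxy]phenyl}tetrahydro-1H,3H-furo[3,4-c]furan-3a(4H)-yl]ethan-1-one, via oxocarbenium tin alkoxide 12 (not isolated), via bicyclic tertiary carbocation 13 (not isolated)
Conditions: SnCl4 (2 equiv), CH2Cl2, −78 to −23 °C; aq NaHCO3
Reagents that add atoms: none
Why: SnCl4 ionises the dioxolane at the tertiary C–O bond to the (E)-oxocarbenium ion 12, C-4 of the dihydrofuran adds to its carbon through a chair (Prins cyclisation) to form the C-1–C-6a bond and the tertiary cation 13, and the stannylated oxygen then drives a 1,2-shift of the O–CH2 carbon to the cationic carbon (pinacol rearrangement), which contracts the oxane to ring B and leaves the acetyl group at C-3a. The closest known reaction type is the pinacol-terminated Prins cyclisation of 4-alkenyl-1,3-dioxolanes to 3-acyltetrahydrofurans. The oxane closes by 6-endo attack of the ring alkene on the oxocarbenium ion, and the tetrahydrofuran (ring B) closes by the ring-contracting 1,2-alkyl shift. C-1 is controlled by the equatorial place of the veratryl group on the (E)-oxocarbenium ion in the chair, which puts it cis to the acetyl group and exo; C-6a and C-3a are controlled by the cis geometry of the ring alkene (cis fusion) and by approach of the tether on the face of the dihydrofuran anti to its C-2 aryl group, so that the one existing centre fixes the absolute configuration. The step needs the pinacol shift to outrun a hydride shift from the neighbouring benzylic carbon and ionisation of the allylic benzylic C–O bond; the tin alkoxide next to the cation, the low temperature and the fact that only the oxocarbenium ion on the primary oxygen can reach the alkene through a six-membered chair should secure this.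

Step 8
Reactants: 14 1-[(1S,3aS,4R,6aR)-1-(3,4-dimethoxyphenyl)-4-{3-methoxy-4-[tri(propan-2-yl)silyloxy]phenyl}tetrahydro-1H,3H-furo[3,4-c]furan-3a(4H)-yl]ethan-1-one
Product: 15 (1S,3aS,4R,6aR)-1-(3,4-dimethoxyphenyl)-4-{3-methoxy-4-[tri(propan-2-yl)silyloxy]phenyl}tetrahydro-1H,3H-furo[3,4-c]furan-3a(4H)-yl acetate
Conditions: mCPBA, NaHCO3, CH2Cl2, 0 °C to rt
Reagents that add atoms: 3-chloroperoxybenzoic acid (mCPBA), OOC(=O)c1cccc(Cl)c1
Why: Baeyer–Villiger oxidation, in which after peracid addition to the methyl ketone the tertiary ring-fusion carbon migrates in preference to methyl and with retention, so that the angular acetyl group becomes the C-3a acetate with its configuration unchanged.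

Step 9
Reactants: 15 (1S,3aS,4R,6aR)-1-(3,4-dimethoxyphenyl)-4-{3-methoxy-4-[tri(propan-2-yl)silyloxy]phenyl}tetrahydro-1H,3H-furo[3,4-c]furan-3a(4H)-yl acetate
Product: 16 (1S,3aS,4R,6aR)-1-(3,4-dimethoxyphenyl)-4-(4-hydroxy-3-methoxyphenyl)tetrahydro-1H,3H-furo[3,4-c]furan-3a(4H)-yl acetate (CNP0107105.1)
Conditions: Bu4NF, AcOH, THF, 0 °C
Reagents that add atoms: none
Why: Fluoride-mediated desilylation of the aryl silyl ether, buffered with acetic acid, should release the phenol while the hindered tertiary acetate and both benzylic ethers remain intact.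

Compound list
1 | vanillin (4-hydroxy-3-methoxybenzaldehyde) | COc1cc(C=O)ccc1O | starting material
2 | 3-methoxy-4-[tri(propan-2-yl)silyloxy]benzaldehyde | COc1cc(C=O)ccc1O[Si](C(C)C)(C(C)C)C(C)C | intermediate
3 | propyne | CC#C | starting material
4 | methyl(prop-1-yn-1-yl)zinc | C[Zn]C#CC | intermediate
5 | (1R)-1-{3-methoxy-4-[tri(propan-2-yl)silyloxy]phenyl}but-2-yn-1-ol | COc1cc([C@H](C#CC)O)ccc1O[Si](C(C)C)(C(C)C)C(C)C | intermediate
6 | allyl bromide (3-bromoprop-1-ene) | C=CCBr | starting material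
7 | {2-methoxy-4-[(1R)-1-(prop-2-en-1-yloxy)but-2-yn-1-yl]phenoxy}tri(propan-2-yl)silane | COc1cc([C@H](C#CC)OCC=C)ccc1O[Si](C(C)C)(C(C)C)C(C)C | intermediate
8 | {2-methoxy-4-[(2R)-3-(prop-1-en-2-yl)-2,5-dihydrofuran-2-yl]phenoxy}tri(propan-2-yl)silane | COc1cc([C@H]2OCC=C2C(C)=C)ccc1O[Si](C(C)C)(C(C)C)C(C)C | intermediate
9 | 2-[(2R)-2-{3-methoxy-4-[tri(propan-2-yl)silyloxy]phenyl}-2,5-dihydrofuran-3-yl]propane-1,2-diol, both epimers at the carbinol carbon | COc1cc([C@H]2OCC=C2C(C)(O)CO)ccc1O[Si](C(C)C)(C(C)C)C(C)C | intermediate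
10 | veratraldehyde (3,4-dimethoxybenzaldehyde) | COc1ccc(C=O)cc1OC | starting material
11 | {4-[(2R)-3-[2-(3,4-dimethoxyphenyl)-4-methyl-1,3-dioxolan-4-yl]-2,5-dihydrofuran-2-yl]-2-methoxyphenoxy}tri(propan-2-yl)silane, mixture at dioxolane C-2 and C-4 | COc1cc([C@H]2OCC=C2C3(C)COC(c4ccc(OC)c(OC)c4)O3)ccc1O[Si](C(C)C)(C(C)C)C(C)C | intermediate
12 | (E)-oxocarbenium ion on the primary oxygen, tertiary oxygen bound to tin as tetrachlorostannate (zwitterion from ring opening of 11) | COc1cc([C@H]2OCC=C2C(C)(C/[O+]=C/c3ccc(OC)c(OC)c3)O[Sn-](Cl)(Cl)(Cl)Cl)ccc1O[Si](C(C)C)(C(C)C)C(C)C | intermediate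
13 | Prins cation: oxane fused to the tetrahydrofuran, tertiary carbocation at the future C-3a, tin alkoxide on the adjacent carbinol carbon | COc1cc([C@H]2OC[C@@H]3[C@@H](c4ccc(OC)c(OC)c4)OCC(C)(O[Sn-](Cl)(Cl)(Cl)Cl)[C+]23)ccc1O[Si](C(C)C)(C(C)C)C(C)C | intermediate
14 | 1-[(1S,3aS,4R,6aR)-1-(3,4-dimethoxyphenyl)-4-{3-methoxy-4-[tri(propan-2-yl)silyloxy]phenyl}tetrahydro-1H,3H-furo[3,4-c]furan-3a(4H)-yl]ethan-1-one (both aryl groups exo, cis ring fusion, acetyl at the ring fusion) | COc1cc([C@H]2OC[C@@H]3[C@@H](c4ccc(OC)c(OC)c4)OC[C@]23C(C)=O)ccc1O[Si](C(C)C)(C(C)C)C(C)C | intermediate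
15 | (1S,3aS,4R,6aR)-1-(3,4-dimethoxyphenyl)-4-{3-methoxy-4-[tri(propan-2-yl)silyloxy]phenyl}tetrahydro-1H,3H-furo[3,4-c]furan-3a(4H)-yl acetate | COc1cc([C@H]2OC[C@@H]3[C@@H](c4ccc(OC)c(OC)c4)OC[C@]23OC(C)=O)ccc1O[Si](C(C)C)(C(C)C)C(C)C | intermediate
16 | (1S,3aS,4R,6aR)-1-(3,4-dimethoxyphenyl)-4-(4-hydroxy-3-methoxyphenyl)tetrahydro-1H,3H-furo[3,4-c]furan-3a(4H)-yl acetate | COc1cc([C@H]2OC[C@@H]3[C@@H](c4ccc(OC)c(OC)c4)OC[C@]23OC(C)=O)ccc1O | target

Total step count: 9. Longest linear sequence: 9 steps (from vanillin 1).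

Steps most likely to fail

Step 7 (key step). The veratryl-stabilised oxocarbenium ion is a weak electrophile and the ring alkene is flanked by two allylic C–O bonds, so the Prins addition may be slow. That would let a hydride shift to the cation, ionisation of the allylic benzylic ether or Lewis-acid epimerisation at C-1 of the product compete. The fallback takes the aryl group out of the cationic cascade and adds it afterwards by cross-coupling. It sets out from diol 9: acetalisation with ethyl glyoxylate (PPTS, PhH, reflux) should give ethyl 4-methyl-4-[(2R)-2-{3-methoxy-4-[tri(propan-2-yl)silyloxy]phenyl}-2,5-dihydrofuran-3-yl]-1,3-dioxolane-2-carboxylate F1. Its far more electrophilic oxocarbenium ion should undergo the same SnCl4-promoted Prins–pinacol sequence (CH2Cl2, −78 °C) to ethyl (1S,3aS,4R,6aR)-3a-acetyl-4-{3-methoxy-4-[tri(propan-2-yl)silyloxy]phenyl}tetrahydro-1H,3H-furo[3,4-c]furan-1-carboxylate F2. Hydrolysis with Me3SnOH (1,2-dichloroethane, 60 °C) gives (1S,3aS,4R,6aR)-3a-acetyl-4-{3-methoxy-4-[tri(propan-2-yl)silyloxy]phenyl}tetrahydro-1H,3H-furo[3,4-c]furan-1-carboxylic acid F3. Decarboxylative arylation of F3 with 4-iodo-1,2-dimethoxybenzene (Ir[dF(CF3)ppy]2(dtbbpy)PF6, NiCl2·glyme, 4,4'-di-tert-butyl-2,2'-bipyridine, Cs2CO3, DMF, blue light) is expected to deliver the aryl group to the α-oxy radical on the convex face. The fallback comes back to the route at ketone 14.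

Step 5. Osmylation may fail to discriminate between the two alkenes of the conjugated diene or run on to the tetraol. The fallback replaces dihydroxylation and acetalisation by epoxidation and epoxide-to-dioxolane conversion. It sets out from diene 8: dimethyldioxirane (acetone, −20 °C) should epoxidise the more nucleophilic exocyclic alkene to {2-methoxy-4-[(2R)-3-(2-methyloxiran-2-yl)-2,5-dihydrofuran-2-yl]phenoxy}tri(propan-2-yl)silane F4. Insertion of veratraldehyde 10 into the tertiary allylic C–O bond of the oxirane (BF3·OEt2 cat., CH2Cl2, −78 °C) then comes back to the route at acetal 11 without passing through diol 9.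

Step 2. The catalytic alkynylation may give insufficient enantioselectivity, or add slowly, with an electron-rich aldehyde and a small gaseous alkyne. The fallback separates bond formation from stereocontrol. It sets out from aldehyde 2: prop-1-ynylmagnesium bromide (THF, −78 °C) gives racemic 1-{3-methoxy-4-[tri(propan-2-yl)silyloxy]phenyl}but-2-yn-1-ol F5. MnO2 (CH2Cl2, rt) oxidises it to 1-{3-methoxy-4-[tri(propan-2-yl)silyloxy]phenyl}but-2-yn-1-one F6. Reduction with (R)-Alpine-Borane (THF, rt), which treats the alkynyl group as the small substituent, comes back to the route at the (R)-alcohol 5.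

Further compounds
F1 | step 7 | ethyl 4-methyl-4-[(2R)-2-{3-methoxy-4-[tri(propan-2-yl)silyloxy]phenyl}-2,5-dihydrofuran-3-yl]-1,3-dioxolane-2-carboxylate (diastereomer mixture) | COc1cc([C@H]2OCC=C2C3(C)COC(C(=O)OCC)O3)ccc1O[Si](C(C)C)(C(C)C)C(C)C
F2 | step 7 | ethyl (1S,3aS,4R,6aR)-3a-acetyl-4-{3-methoxy-4-[tri(propan-2-yl)silyloxy]phenyl}tetrahydro-1H,3H-furo[3,4-c]furan-1-carboxylate | COc1cc([C@H]2OC[C@@H]3[C@@H](C(=O)OCC)OC[C@]23C(C)=O)ccc1O[Si](C(C)C)(C(C)C)C(C)C
F3 | step 7 | (1S,3aS,4R,6aR)-3a-acetyl-4-{3-methoxy-4-[tri(propan-2-yl)silyloxy]phenyl}tetrahydro-1H,3H-furo[3,4-c]furan-1-carboxylic acid | COc1cc([C@H]2OC[C@@H]3[C@@H](C(=O)O)OC[C@]23C(C)=O)ccc1O[Si](C(C)C)(C(C)C)C(C)C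
F4 | step 5 | {2-methoxy-4-[(2R)-3-(2-methyloxiran-2-yl)-2,5-dihydrofuran-2-yl]phenoxy}tri(propan-2-yl)silane (both oxirane epimers) | COc1cc([C@H]2OCC=C2C3(C)CO3)ccc1O[Si](C(C)C)(C(C)C)C(C)C
F5 | step 2 | 1-{3-methoxy-4-[tri(propan-2-yl)silyloxy]phenyl}but-2-yn-1-ol (racemic) | COc1cc(C(O)C#CC)ccc1O[Si](C(C)C)(C(C)C)C(C)C
F6 | step 2 | 1-{3-methoxy-4-[tri(propan-2-yl)silyloxy]phenyl}but-2-yn-1-one | COc1cc(C(=O)C#CC)ccc1O[Si](C(C)C)(C(C)C)C(C)C
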